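**Strategy.** Everything rests on closing ring A between C3 and C4 (eremophilane numbering). The precursor is a carane-derived ring B that carries, cis to each other, a vinyl group (C4=C15) on the quaternary C5 and a 3-oxopropyl chain (C1–C3) on C10. Hydrogen-atom transfer from an iron hydride to the vinyl group creates the C15 methyl group and a C4 radical, which closes ring A onto the C3 aldehyde and sets C3 and C4 all-equatorial in one operation. The gem-dimethylcyclopropane of (+)-3-carene first steers C5 and C10, then becomes the C7 isopropenyl group, and the C8/C9 oxygens come from a face-selective dihydroxylation.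

Key step: step 4

Remark: eremophilane numbering is used from compound 6 on, carane numbering for 1–5. β is the face of the C5 methyl group (C14), which is also the face of the cyclopropane bridge. (+)-3-Carene is taken as the (1S,6R) enantiomer. Senecioyl = 3-methylbut-2-enoyl; angeloyl = (Z)-2-methylbut-2-enoyl. The C9 carbinol configuration of 8 is left open because step 7 erases it.

Step 1
Reactants: 1 (+)-3-carene
Product: 2 (1S,6R)-car-3-en-5-one
Conditions: t-BuOOH, CrO3 (cat.), CH2Cl2, rt
Reagents that add atoms: tert-butyl hydroperoxide, CC(C)(C)OO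
Why: Chromium-catalysed allylic C–H oxidation should attack the C5 methylene, which is allylic to the unsubstituted alkene CH and cyclopropylcarbinylic, and give the β-methyl enone without touching the two stereocentres.

Step 2
Reactants: 2 (1S,6R)-car-3-en-5-one
Product: 4 (1S,6R)-3-methyl-4-(prop-2-yn-1-yl)-3-vinylcaran-5-one (vinyl and propargyl cis to each other and anti to the cyclopropane bridge, 3-methyl syn to it), via bromomagnesium enolate 3 (not isolated)
Conditions: CH2=CHMgBr, CuBr·SMe2 (cat.), THF, −40 °C; then propargyl bromide, DMPU, −40 to 0 °C; crude product: NaOMe (cat.), MeOH, rt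
Reagents that add atoms: vinylmagnesium bromide, C=C[Mg]Br; propargyl bromide, C#CCBr
Why: Copper-catalysed conjugate addition followed by enolate alkylation: the vinyl group should add to the β-carbon anti to the cyclopropane (its endo methyl shields the syn face) and set C5, and the methoxide equilibration should leave the propargyl group on C10 pseudo-equatorial and anti to the bridge, because the syn position clashes with the endo methyl.

Step 3
Reactants: 4 the propargyl ketone
Product: 5 3-[(1S,6R)-3-methyl-5-oxo-3-vinylcaran-4-yl]propanal (same configuration as 4)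
Conditions: [CpRu(MeCN)3]PF6 (cat.), 5,5′-bis(trifluoromethyl)-2,2′-bipyridine (cat.), NMP/H2O, 25 °C
Reagents that add atoms: water, O
Why: Ruthenium-catalysed anti-Markovnikov hydration of the terminal alkyne through a metal vinylidene should give the aldehyde and leave the vinyl group, the ketone and the cyclopropane untouched; no stereocentre is formed.

Step 4
Reactants: 5 the vinyl keto aldehyde
Product: 6 3α-hydroxy-8,11-cyclo-10βH-eremophilan-9-one (4β,5β-dimethyl; cyclopropane C7–C8–C11 on the β face)
Conditions: Fe(acac)3 (0.5 equiv), PhSiH3, EtOH/(CH2OH)2, 60 °C, degassed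
Reagents that add atoms: none
Why: An iron hydride generated from Fe(acac)3 and PhSiH3 transfers a hydrogen atom to the terminal carbon C15 of the only alkene (Markovnikov MHAT), which creates the C15 methyl group and a secondary radical at C4; this radical adds to the C3 aldehyde carbon, and the resulting alkoxy radical is reduced by divalent iron and protonated by ethanol. The closest known reaction type is the iron-hydride HAT-triggered reductive cyclization of alkene-tethered ketones, together with the intermolecular addition of HAT-generated alkyl radicals to aldehydes. Ring A is closed in the 6-exo-trig mode onto the C=O group, and only a cis ring fusion is possible because the pseudo-axial vinyl group on C5 and the pseudo-equatorial chain on C10 are cis on ring B. At C4 the planar radical should cyclize through a chair in which C15 is equatorial (β), since an axial C15 would be syn-axial to C9; at C3 the oxygen should go equatorial (α) to avoid the axial C14 methyl, and the reversibility of radical addition to C=O funnels material into this all-equatorial isomer. The step needs chemoselective HAT and six-ring closure: the vinyl group is the sole alkene, and attack of the C4 radical on the C9 ketone would give a cyclobutanol and should not compete.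

Step 5
Reactants: 6 the hydroxy ketone
Product: 7 3α-senecioyloxy-8,11-cyclo-10βH-eremophilan-9-one
Conditions: 3-methylbut-2-enoyl chloride, pyridine, DMAP (cat.), CH2Cl2, 0 °C
Reagents that add atoms: 3-methylbut-2-enoyl chloride, CC(C)=CC(=O)Cl
Why: DMAP-catalysed acylation of the equatorial secondary alcohol; the weak base pyridine should avoid the vinylketene pathway that deconjugates the senecioyl group.

Step 6
Reactants: 7 the senecioate ketone
Product: 8 3α-senecioyloxy-8,11-cyclo-10βH-eremophilan-9-ol (C9 epimers)
Conditions: NaBH4, MeOH, 0 °C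
Reagents that add atoms: none
Why: Borohydride reduction of the cyclopropyl ketone, with the conjugated ester inert; the new C9 configuration is irrelevant because C9 becomes sp2 in step 7.

Step 7
Reactants: 8 the cyclopropyl carbinol
Product: 9 11-chloro-3α-senecioyloxy-10βH-eremophil-8-ene (2-chloropropan-2-yl group on C7, β)
Conditions: HCl (4 M in 1,4-dioxane), ZnCl2 (cat.), CH2Cl2, −20 to 0 °C
Reagents that add atoms: hydrogen chloride, Cl
Why: Julia-type cyclopropylcarbinyl to homoallyl rearrangement: ionization at C9 is assisted by cleavage of the C8–C11 bond to the tertiary cation, which chloride captures, so that the C8=C9 alkene appears while the future isopropenyl group stays masked and C7 keeps its configuration.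

Step 8
Reactants: 9 the homoallylic chloride
Product: 10 11-chloro-3α-senecioyloxy-10βH-eremophilane-8β,9β-diol
Conditions: OsO4 (cat.), NMO, acetone/H2O, 0 °C to rt
Reagents that add atoms: N-methylmorpholine N-oxide, C[N+]1([O-])CCOCC1; water, O
Why: Upjohn syn-dihydroxylation of the only electron-rich alkene from the convex β face (the α face is covered by ring A through the axial C4) should set C8 and C9 as the cis β,β-diol, with the electron-poor senecioate alkene reacting much more slowly.

Step 9
Reactants: 10 the chloro diol
Product: 11 3α-senecioyloxy-10βH-eremophil-11-ene-8β,9β-diol (7β-isopropenyl)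
Conditions: DBU, toluene, 90 °C
Reagents that add atoms: none
Why: E2 dehydrochlorination of the tertiary chloride by a hindered amidine base should remove one of the six accessible methyl hydrogens (Hofmann-type regiochemistry) and unveil the isopropenyl group.

Step 10
Reactants: 11 the isopropenyl diol
Product: 12 9β-angeloyloxy-8β-hydroxy-3α-senecioyloxy-10βH-eremophil-11-ene
Conditions: angelic acid, 2,4,6-trichlorobenzoyl chloride, Et3N, toluene, rt; then 11, 75 °C
Reagents that add atoms: angelic acid, C/C=C(/C)C(=O)O
Why: Yamaguchi esterification through the mixed anhydride: the equatorial C9 hydroxyl should react in preference to the axial C8 hydroxyl next to the isopropenyl group, and the absence of DMAP should keep the Z enoate from isomerizing.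

Step 11
Reactants: 12 the hydroxy diester
Product: 13 (3R,4R,5R,7R,9R,10S)-9-angeloyloxy-3-senecioyloxyeremophil-11-en-8-one (target)
Conditions: Dess–Martin periodinane, NaHCO3, CH2Cl2, 0 °C to rt
Reagents that add atoms: none
Why: Dess–Martin oxidation of the remaining axial alcohol under buffered, non-basic conditions should give the ketone without epimerizing C7 or C9 (both already equatorial) and without moving the isopropenyl double bond into conjugation.

**Compound list**

1 | (+)-3-carene, (1S,6R)-3,7,7-trimethylbicyclo[4.1.0]hept-3-ene | CC1=CC[C@@H]2[C@H](C1)C2(C)C | starting material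
2 | (1S,6R)-car-3-en-5-one | CC1=CC(=O)[C@@H]2[C@H](C1)C2(C)C | intermediate
3 | bromomagnesium enolate of 3-methyl-3-vinylcaran-5-one (vinyl anti to the bridge) | C=C[C@@]1(C)C[C@H]2[C@H](C2(C)C)C(O[Mg]Br)=C1 | intermediate
4 | (1S,6R)-3-methyl-4-(prop-2-yn-1-yl)-3-vinylcaran-5-one, vinyl and propargyl anti to the bridge | C=C[C@@]1(C)C[C@H]2[C@H](C2(C)C)C(=O)[C@H]1CC#C | intermediate
5 | 3-[(1S,6R)-3-methyl-5-oxo-3-vinylcaran-4-yl]propanal | C=C[C@@]1(C)C[C@H]2[C@H](C2(C)C)C(=O)[C@H]1CCC=O | intermediate
6 | 3α-hydroxy-8,11-cyclo-10βH-eremophilan-9-one | C[C@H]1[C@H](O)CC[C@@H]2C(=O)[C@@H]3[C@@H](C3(C)C)C[C@]12C | intermediate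
7 | 3α-senecioyloxy-8,11-cyclo-10βH-eremophilan-9-one | CC(C)=CC(=O)O[C@@H]1CC[C@@H]2C(=O)[C@@H]3[C@@H](C3(C)C)C[C@]2(C)[C@H]1C | intermediate
8 | 3α-senecioyloxy-8,11-cyclo-10βH-eremophilan-9-ol (C9 epimers) | CC(C)=CC(=O)O[C@@H]1CC[C@@H]2C(O)[C@@H]3[C@@H](C3(C)C)C[C@]2(C)[C@H]1C | intermediate
9 | 11-chloro-3α-senecioyloxy-10βH-eremophil-8-ene | CC(C)=CC(=O)O[C@@H]1CC[C@@H]2C=C[C@@H](C(C)(C)Cl)C[C@]2(C)[C@H]1C | intermediate
10 | 11-chloro-3α-senecioyloxy-10βH-eremophilane-8β,9β-diol | CC(C)=CC(=O)O[C@@H]1CC[C@@H]2[C@@H](O)[C@@H](O)[C@@H](C(C)(C)Cl)C[C@]2(C)[C@H]1C | intermediate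
11 | 3α-senecioyloxy-10βH-eremophil-11-ene-8β,9β-diol | CC(C)=CC(=O)O[C@@H]1CC[C@@H]2[C@@H](O)[C@@H](O)[C@@H](C(C)=C)C[C@]2(C)[C@H]1C | intermediate
12 | 9β-angeloyloxy-8β-hydroxy-3α-senecioyloxy-10βH-eremophil-11-ene | CC(C)=CC(=O)O[C@@H]1CC[C@@H]2[C@@H](OC(=O)/C(C)=C\C)[C@@H](O)[C@@H](C(C)=C)C[C@]2(C)[C@H]1C | intermediate
13 | (3R,4R,5R,7R,9R,10S)-9-angeloyloxy-3-senecioyloxyeremophil-11-en-8-one | C=C(C)[C@H]1C[C@@]2(C)[C@H](CC[C@@H](OC(=O)C=C(C)C)[C@@H]2C)[C@@H](OC(=O)/C(C)=C\C)C1=O | target

**Step count and risks**

Total step count: 11. Longest linear sequence: 11 steps (fully linear from 1).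

The three steps most likely to fail:

1. Step 4. The C4 radical may be reduced before it cyclizes (net hydrogenation of the vinyl group), or the alkoxy radical may fragment back to the open chain before it is reduced. The fallback reverses the radical polarity with a ketyl–olefin cyclization and sets out from 4. The ketone is reduced (NaBH4, MeOH) to the cyclopropyl carbinol F1 and silylated (Et3SiCl, imidazole, DMF) to the triethylsilyl ether F2. Alkyne hydration as in step 3 gives the aldehyde F3. SmI2 (HMPA, t-BuOH, THF, 0 °C) then forms the C3 ketyl, which should add 6-exo to C4 of the vinyl group through the same chair, with oxygen and C15 equatorial, to give the hydroxy silyl ether F4. Senecioylation as in step 5 gives the ester F5, and HCl/ZnCl2 as in step 7 removes the silyl group and triggers the rearrangement. The route is rejoined at 9.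

2. Step 2. C-alkylation of the hindered magnesium enolate may be sluggish, O-alkylation or allene formation may compete, and control at C10 may be incomplete. The fallback sets out from 2: the copper-catalysed vinyl addition is run with Me3SiCl to give the trimethylsilyl enol ether F6. A Mukaiyama–Michael addition to acrolein (BF3·OEt2, CH2Cl2, −78 °C) then delivers the three-carbon aldehyde chain directly, anti to the bridge. The route is rejoined at 5, one step shorter.

3. Step 10. The acyl group may be transferred to the axial C8 hydroxyl, both hydroxyls may be acylated, or the angeloyl group may isomerize from Z to E on prolonged heating. The fallback sets out from 11: Bu2SnO (toluene, reflux, water removed) gives the dibutylstannylene acetal F7. Treatment with the preformed angelic mixed anhydride at room temperature should transfer the acyl group to the equatorial C9 oxygen, as tin acetals of cis-diols do. The route is rejoined at 12.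

**Further compounds**

F1 | step 4 | 3-methyl-4-(prop-2-yn-1-yl)-3-vinylcaran-5-ol (C5 carbinol epimers, carane numbering) | C=C[C@@]1(C)C[C@H]2[C@H](C2(C)C)C(O)[C@H]1CC#C
F2 | step 4 | triethylsilyl ether of F1 | C=C[C@@]1(C)C[C@H]2[C@H](C2(C)C)C(O[Si](CC)(CC)CC)[C@H]1CC#C
F3 | step 4 | 3-[3-methyl-5-(triethylsilyloxy)-3-vinylcaran-4-yl]propanal | C=C[C@@]1(C)C[C@H]2[C@H](C2(C)C)C(O[Si](CC)(CC)CC)[C@H]1CCC=O
F4 | step 4 | 9-(triethylsilyloxy)-8,11-cyclo-10βH-eremophilan-3α-ol | C[C@H]1[C@H](O)CC[C@@H]2C(O[Si](CC)(CC)CC)[C@@H]3[C@@H](C3(C)C)C[C@]12C
F5 | step 4 | 3α-senecioyloxy-9-(triethylsilyloxy)-8,11-cyclo-10βH-eremophilane | CC(C)=CC(=O)O[C@@H]1CC[C@@H]2C(O[Si](CC)(CC)CC)[C@@H]3[C@@H](C3(C)C)C[C@]2(C)[C@H]1C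
F6 | step 2 | trimethylsilyl enol ether of 3-methyl-3-vinylcaran-5-one | C=C[C@@]1(C)C[C@H]2[C@H](C2(C)C)C(O[Si](C)(C)C)=C1
F7 | step 10 | 8β,9β-O-dibutylstannylene acetal of 11 | CC(C)=CC(=O)O[C@@H]1CC[C@@H]2[C@H]3O[Sn](CCCC)(CCCC)O[C@H]3[C@@H](C(C)=C)C[C@]2(C)[C@H]1C
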